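## Structural features

Compound 18 is a flavonol: a benzene ring A fused to a 4-pyranone ring C (a chromen-4-one), with a 2,5-dihydroxyphenyl ring B joined to C2 through the C2–C1' bond. Ring A carries no hydrogen: C5 has a free hydroxyl hydrogen-bonded to the C4 carbonyl, C6, C7 and C8 carry methoxy groups, and C4a and C8a are the fusion atoms. Ring C carries the enolic 3-hydroxyl between the carbonyl carbon and the carbon bearing ring B. There is no stereocentre, so no stereochemical relationship has to be set; the only spatial element is the twist about C2–C1' caused by the 2'-oxygen. The fragile parts are the free hydroquinone of ring B (oxidised to a quinone by air, base or metal oxidants), the 3-hydroxy-4-pyranone (attacked by hydroxide at C2 and cleaved oxidatively as its metal salt) and the three neighbouring methyl ethers, which a strong Lewis acid can remove one after another once C5 is free. The real difficulty is to place five contiguous oxygen atoms on ring A with exactly one of them free, and to bring an oxygen to C3 between a hindered aryl group and a carbonyl group. The key step uses the fact that C4a lies between the two oxygen-bearing carbons C5 and C8a. Ring A therefore maps onto mirror-symmetric pentamethoxybenzene: its single C–H becomes C4a, one flanking methoxy oxygen becomes O1 by attack on C2, and the other stays as the peri 5-ether, the only ether that can chelate a Lewis acid together with the C4 carbonyl.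

## Logic of the disconnections

18 from 17: three O–alkyl bonds are cut, the two O–CH2Ph bonds on ring B and the O–CH3 bond at C5. They are cut last because the free hydroquinone and the free 5-hydroxyl would not survive the organometallic, oxidative and basic steps. The gain is that 17 differs from 18 only in masking groups, all removable by one reagent. The demand is that a chelating boron Lewis acid removes the benzyl groups and only the peri methyl group, and that the benzyl cations are trapped before they alkylate ring B.

17 from 16: the C3–O bond is cut. The C3–I bond is the direct output of the ring closure, so the oxygen can enter by substitution at an sp2 carbon. The gain is that no separate C–H oxidation of a flavone is needed. The demand is that copper-mediated C–O bond formation at a hindered iodide outruns hydroxide attack at C2, and that oxygen is kept away from the flavonolate.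

16 from 15: the O1–C2 bond (ring C) and the C3–I bond are cut, together with the return of one methyl group to the ring A oxygen. This is the one cut that removes a ring and sets the C3 handle at once. The gain is an acyclic ynone whose ring A is symmetric, so no regiochemical choice exists between its two ortho oxygens. The demand is 6-endo closure by a ring A oxygen, not 5-exo closure, attack by the ring B ether oxygen, or iodination of ring B.

15 from 14, and 14 from 13 and 8: the ketone is taken back to the carbinol, and the bond between the carbinol carbon (future C4) and the alkyne carbon (future C3) is cut. The gain is convergence into a ring A half and a ring B half of similar size. The demand is clean 1,2-addition of 13 (made from 12) to a hindered but non-enolisable aldehyde, and an oxidant that touches only the activated alcohol.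

8 from 5, and 5 from 4 and 1: the C4a–CHO bond is cut, then one O–CH3 bond, then the ring C–O bond of 4. Each cut follows a directed metalation: 5 has one C–H only, and 1 has two equivalent ones. The gain is a cheap tetraoxygenated arene as the source of ring A. The demand is monolithiation of 1 (through 2 and 3) and a mild oxidation that does not take the electron-rich phenol further.

12 from 11, and 11 from 9 and 10: the terminal alkyne carbon is removed (one-carbon homologation of an aldehyde) and the two O–benzyl bonds are cut, each leading back to one molecule of 10. The gain is a commercial dihydroxybenzaldehyde that already has the ring B oxygen pattern. The demand is complete double benzylation, including the chelated 2-hydroxyl, and a homologation that tolerates benzyl ethers and gives the terminal alkyne in one operation.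

## Other disconnections considered

Alternative 1: The cut is the O1–C8a bond.
- Forward key step: the 1,3-diketone A1 has ring A as a 2,5-dihydroxy-3,4-dimethoxyphenyl ketone, a methoxymethyl ether on the central carbon and a bis(methoxymethyl)-protected ring B. Ag2O would oxidise its ring A to the quinone level. The enol oxygen of the far carbonyl would add to the unsubstituted quinone carbon, and enolisation would give the 5,8-hydroquinone A2.
- In favour: the C3 oxygen is in the chain from the start, so no late C3 functionalisation and no hot hydroxide on an iodopyranone are needed. On this point the alternative is the better plan. The closure is mild and neutral, and ring A needs only four oxygens at the outset, because the fifth C–O bond is made by the cyclisation.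
- Against: A2 has free hydroxyls at C5 and C8, so the 8-methyl ether must be added afterwards, relying on the lower reactivity of the chelated 5-hydroxyl. A2 is itself a hydroquinone that the oxidant could take on to the 5,8-quinone. A1 is a triply oxygenated diketone with a free, air-sensitive hydroquinone and needs its own multistep assembly.
- Comparison: on structure both plans separate C5 from its neighbours by the same hydrogen-bond or chelation argument and are about equal, but the chosen plan does so by removing a group in the last step and not by adding one. On mechanism both close ring C by oxygen attack on an electron-poor carbon; the chosen closure also leaves the C3 handle. On step economy the alternative is expected to be longer (making A1, methylation, deprotection).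

Alternative 2: The cut is the C3–C4 bond.
- Forward key step: a triazolium-derived N-heterocyclic carbene would add to the aromatic aldehyde of the dialdehyde A3. The acyl anion equivalent so formed would add to the aliphatic aldehyde and close ring C as the trans-3-hydroxyflavanone A4. A later dehydrogenation of C2–C3 would give the flavonol level.
- In favour: the 5-oxygen is carried as a benzyl ether from the start, so the end-game is one hydrogenolysis with no Lewis-acid demethylation beside three methoxy groups. On this point the alternative is the better plan. The closure is metal-free and the C3 oxygen arrives in the right place.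
- Against: 18 has no stereocentre, so the two stereocentres of A4 are made only to be erased, at the cost of an extra oxidation on a substrate with two electron-rich rings. A3 is an α-aryl-α-aryloxy acetaldehyde, enolisable and prone to aldol and elimination pathways. The carbene must choose the aromatic aldehyde, which is flanked by two ortho oxygens and is the less electrophilic of the two; the other choice leads to the regioisomeric acyloin. The ring A salicylaldehyde needed for A3 has three kinds of oxygen substituent and is harder to reach than symmetric 5.
- Comparison: on structure the alternative settles the C5 question earlier and more cleanly. On mechanism an umpolung C–C bond formation replaces an electrophilic C–O closure, but it delivers ring C at the wrong oxidation level. On step economy the chosen plan is expected to be shorter.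

Alternative 3: The cut runs through ring A: the C4a–C5 bond is made in the key step and the C8–C8a bond in the step before it.
- Forward key step: the C6-metallated form of the pyranone A5 would add to one carbonyl of dimethyl squarate A6 to give the cyclobutenone A7. Heating A7 would open the four-membered ring by a 4π electrocyclic process. The ketene carbon so released would bond to the pyranone carbon that becomes C4a (6π closure), and tautomerisation would give the 5,8-hydroquinone A8 (Moore rearrangement).
- In favour: ring A is built from a cheap C4 unit that already holds the 6,7-dimethoxy pair and the two carbons that become C5 and C8, so no polyoxygenated arene is needed. The key step needs no reagent. The C3 oxygen is in place and the 5-hydroxyl arrives free, so the end-game could again be a hydrogenolysis. On these two points the alternative is the better plan.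
- Against: the nucleophile is a 4-pyranone metallated next to the ring oxygen while carrying its own electrophilic carbonyl, which is a much less secure species than the aryl- and alkenyllithiums normally added to squarates. The pyranone C=C bond is part of a cross-conjugated vinylogous ester and may be a reluctant partner in the 6π closure. A8 has a free 8-hydroxyl that must be methylated selectively, as in alternative 1. A5 itself requires a separate synthesis.
- Comparison: on structure the alternative matches the 5,6,7,8-oxygen pattern elegantly but leaves the 5/8 differentiation to a later step. On mechanism it is a pericyclic cascade, against a polar cyclisation in the chosen plan; both are free of stereochemical issues and are equal in that respect. On step economy the chosen plan is expected to be shorter and rests on more familiar bond formations.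

Key step: step 8

Remarks on the chemistry:
- Structures 15 and 16 were compared atom by atom with 18 (oxygens at C5 to C8, iodine at C3, ring B 2,5-dioxygenated); they are consistent with it.
- The benzyl ethers of 15 are kept. They survive the organolithium, MnO2, ICl and hydroxide steps and leave in the same operation that frees the 5-hydroxyl.
- Step 4 consumes two molecules of 10, one for each phenol of 9; the second one is entered as an atom-adding reagent.
- Three choices keep the route short: a one-pot hydroxylation of 1, a one-step alkyne synthesis for 12, and a benzyl-cation scavenger in the last step.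
- Compounds 14 and 7 are formed as racemates; the stereocentre of 14 is removed in step 7.
- Only intermediates that persist in the flask until the next reagent is added are numbered.

## Steps

Step 1
Reactants: 1 1,2,3,4-tetramethoxybenzene
Product: 4 2,3,4,5-tetramethoxyphenol, via 2,3,4,5-tetramethoxyphenyllithium 2 (not isolated), via lithium aryltrimethoxyborate 3 (not isolated)
Conditions: n-BuLi, TMEDA, THF, 0 °C; B(OMe)3, −78 °C to rt; AcOH, 30% H2O2, 0 °C to rt
Reagents that add atoms: hydrogen peroxide, OO
Why: Methoxy-directed ortho-lithiation of 1 at one of its two equivalent C–H positions gives 2, which B(OMe)3 traps as the borate 3; peroxide oxidation with aryl migration from boron to oxygen then gives the phenol (directed metalation–borylation–oxidation).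

Step 2
Reactants: 4 2,3,4,5-tetramethoxyphenol
Product: 5 pentamethoxybenzene
Conditions: MeI, K2CO3, acetone, reflux
Reagents that add atoms: iodomethane, CI
Why: Williamson O-methylation of the phenoxide of 4; the product is mirror-symmetric and has a single ring C–H.

Step 3
Reactants: 5 pentamethoxybenzene
Product: 8 2,3,4,5,6-pentamethoxybenzaldehyde, via pentamethoxyphenyllithium 6 (not isolated), via lithium hemiaminal alkoxide 7 (not isolated)
Conditions: n-BuLi, THF, 0 °C; DMF, 0 °C to rt; H2O
Reagents that add atoms: N,N-dimethylformamide, CN(C)C=O
Why: The only ring hydrogen of 5 lies between two methoxy groups and is removed by n-BuLi (directed ortho-lithiation) to give 6; addition to DMF gives the stable hemiaminal alkoxide 7, which releases the aldehyde only on aqueous work-up, so over-addition cannot occur (Bouveault-type formylation).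

Step 4
Reactants: 9 2,5-dihydroxybenzaldehyde; 10 benzyl bromide
Product: 11 2,5-bis(benzyloxy)benzaldehyde
Conditions: BnBr (2.3 equiv in all), K2CO3, DMF, 60 °C
Reagents that add atoms: benzyl bromide (second equivalent of 10), BrCc1ccccc1
Why: Double Williamson benzylation, one molecule of 10 for each phenoxide of 9; the chelated 2-hydroxyl reacts more slowly, so a slight excess of 10 and gentle warming are planned.

Step 5
Reactants: 11 2,5-bis(benzyloxy)benzaldehyde
Product: 12 1,4-bis(benzyloxy)-2-ethynylbenzene
Conditions: (MeO)2P(O)C(N2)C(O)Me, K2CO3, MeOH/THF, 0 °C to rt
Reagents that add atoms: dimethyl (1-diazo-2-oxopropyl)phosphonate, CC(=O)C(=[N+]=[N-])P(=O)(OC)OC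
Why: Seyferth–Gilbert homologation in the Ohira–Bestmann variant: methanolysis of the reagent gives the diazomethylphosphonate anion, which adds to the non-enolisable aldehyde; loss of dimethyl phosphate and N2 with a 1,2-hydrogen shift gives the terminal alkyne in one step, and benzyl ethers are inert.

Step 6
Reactants: 12 1,4-bis(benzyloxy)-2-ethynylbenzene; 8 2,3,4,5,6-pentamethoxybenzaldehyde
Product: 14 3-[2,5-bis(benzyloxy)phenyl]-1-(2,3,4,5,6-pentamethoxyphenyl)prop-2-yn-1-ol (racemic), via lithium arylacetylide 13 (not isolated)
Conditions: n-BuLi, THF, −78 °C; 8, −78 to 0 °C; H2O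
Reagents that add atoms: none
Why: Deprotonation of the terminal alkyne gives 13, which adds to the non-enolisable aldehyde 8 (acetylide 1,2-addition); the carbinol stereocentre is formed without control and is removed in step 7.

Step 7
Reactants: 14 3-[2,5-bis(benzyloxy)phenyl]-1-(2,3,4,5,6-pentamethoxyphenyl)prop-2-yn-1-ol
Product: 15 3-[2,5-bis(benzyloxy)phenyl]-1-(2,3,4,5,6-pentamethoxyphenyl)prop-2-yn-1-one
Conditions: MnO2, CH2Cl2, rt
Reagents that add atoms: none
Why: MnO2 selectively oxidises the doubly activated (benzylic and propargylic) alcohol to the ynone; the ethers and the alkyne are inert and the only stereocentre disappears.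

Step 8
Reactants: 15 3-[2,5-bis(benzyloxy)phenyl]-1-(2,3,4,5,6-pentamethoxyphenyl)prop-2-yn-1-one
Product: 16 2-[2,5-bis(benzyloxy)phenyl]-3-iodo-5,6,7,8-tetramethoxy-4H-chromen-4-one
Conditions: ICl (1.2 equiv), CH2Cl2, −78 °C, dark; aq Na2S2O3
Reagents that add atoms: iodine monochloride, ClI
Why: ICl adds to the triple bond of 15 to give a bridged iodonium ion whose positive charge lies on the carbon bearing ring B, because the carbonyl group withdraws density from the other alkyne carbon and ring B stabilises the cation. One of the two equivalent ortho methoxy oxygens of ring A attacks this carbon anti to iodine in a 6-endo-dig closure, forming O1–C2 and ring C as a methyloxonium ion. Chloride then removes the methyl group by SN2 attack, releasing chloromethane and the neutral 3-iodochromone 16. The closest known reaction type is the ICl-induced demethylative iodocyclisation of ortho-methoxyaryl alkynyl ketones to 3-iodochromones. No stereocentre is formed. The step needs 6-endo closure by a ring A oxygen in preference to 5-exo closure (an aurone-type product), to attack by the 2'-benzyloxy oxygen (which can reach only the carbonyl-bearing alkyne carbon, in a 5-endo mode) and to iodination of ring B. Ynone polarisation directs the oxygen to the ring B carbon and disfavours the 5-exo and ring B pathways, the mirror symmetry of ring A makes the choice between the two methoxy groups immaterial, and −78 °C with only a slight excess of ICl limits attack on ring B.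

Step 9
Reactants: 16 2-[2,5-bis(benzyloxy)phenyl]-3-iodo-5,6,7,8-tetramethoxy-4H-chromen-4-one
Product: 17 2-[2,5-bis(benzyloxy)phenyl]-3-hydroxy-5,6,7,8-tetramethoxy-4H-chromen-4-one
Conditions: CuI (cat.), 1,10-phenanthroline (cat.), KOH, degassed DMSO/H2O, 100 °C, Ar; aq HCl
Reagents that add atoms: potassium hydroxide, [K+].[OH-]
Why: Ullmann-type copper-catalysed hydroxylation of a C(sp2)–I bond: a phenanthroline-ligated monovalent copper hydroxide inserts into the C3–I bond and C–O bond formation releases the flavonolate, helped by the neighbouring C4 carbonyl; benzyl and methyl ethers are stable to hydroxide, and acidification gives 17.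

Step 10
Reactants: 17 2-[2,5-bis(benzyloxy)phenyl]-3-hydroxy-5,6,7,8-tetramethoxy-4H-chromen-4-one
Product: 18 2-(2,5-dihydroxyphenyl)-3,5-dihydroxy-6,7,8-trimethoxy-4H-chromen-4-one
Conditions: BCl3, C6HMe5, CH2Cl2, −78 to 0 °C; MeOH, H2O, Ar
Reagents that add atoms: none
Why: BCl3 cleaves the two benzyl ethers with loss of benzyl cation, which pentamethylbenzene traps by Friedel–Crafts alkylation; the 5-methoxy group alone can form a six-membered boron chelate with the C4 carbonyl and is demethylated by chloride, whereas the ethers at C6, C7 and C8 lack this activation (chelation-controlled ether cleavage).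

## Compound list

1 | 1,2,3,4-tetramethoxybenzene | COc1ccc(OC)c(OC)c1OC | starting material
2 | (2,3,4,5-tetramethoxyphenyl)lithium | [Li]c1cc(OC)c(OC)c(OC)c1OC | intermediate (not isolated)
3 | lithium trimethoxy(2,3,4,5-tetramethoxyphenyl)borate | [Li+].CO[B-](OC)(OC)c1cc(OC)c(OC)c(OC)c1OC | intermediate (not isolated)
4 | 2,3,4,5-tetramethoxyphenol | Oc1cc(OC)c(OC)c(OC)c1OC | intermediate
5 | pentamethoxybenzene | COc1cc(OC)c(OC)c(OC)c1OC | intermediate
6 | (2,3,4,5,6-pentamethoxyphenyl)lithium | [Li]c1c(OC)c(OC)c(OC)c(OC)c1OC | intermediate (not isolated)
7 | lithium (dimethylamino)(2,3,4,5,6-pentamethoxyphenyl)methanolate (racemic) | [Li+].[O-]C(N(C)C)c1c(OC)c(OC)c(OC)c(OC)c1OC | intermediate (not isolated)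
8 | 2,3,4,5,6-pentamethoxybenzaldehyde | O=Cc1c(OC)c(OC)c(OC)c(OC)c1OC | intermediate
9 | 2,5-dihydroxybenzaldehyde | O=Cc1cc(O)ccc1O | starting material
10 | benzyl bromide | BrCc1ccccc1 | starting material
11 | 2,5-bis(benzyloxy)benzaldehyde | O=Cc1cc(OCc2ccccc2)ccc1OCc1ccccc1 | intermediate
12 | 1,4-bis(benzyloxy)-2-ethynylbenzene | C#Cc1cc(OCc2ccccc2)ccc1OCc1ccccc1 | intermediate
13 | lithium [2,5-bis(benzyloxy)phenyl]acetylide | [Li]C#Cc1cc(OCc2ccccc2)ccc1OCc1ccccc1 | intermediate (not isolated)
14 | 3-[2,5-bis(benzyloxy)phenyl]-1-(2,3,4,5,6-pentamethoxyphenyl)prop-2-yn-1-ol (racemic) | COc1c(OC)c(OC)c(C(O)C#Cc2cc(OCc3ccccc3)ccc2OCc2ccccc2)c(OC)c1OC | intermediate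
15 | 3-[2,5-bis(benzyloxy)phenyl]-1-(2,3,4,5,6-pentamethoxyphenyl)prop-2-yn-1-one | COc1c(OC)c(OC)c(C(=O)C#Cc2cc(OCc3ccccc3)ccc2OCc2ccccc2)c(OC)c1OC | intermediate
16 | 2-[2,5-bis(benzyloxy)phenyl]-3-iodo-5,6,7,8-tetramethoxy-4H-chromen-4-one | COc1c(OC)c(OC)c2c(=O)c(I)c(-c3cc(OCc4ccccc4)ccc3OCc3ccccc3)oc2c1OC | intermediate
17 | 2-[2,5-bis(benzyloxy)phenyl]-3-hydroxy-5,6,7,8-tetramethoxy-4H-chromen-4-one | COc1c(OC)c(OC)c2c(=O)c(O)c(-c3cc(OCc4ccccc4)ccc3OCc3ccccc3)oc2c1OC | intermediate
18 | 2-(2,5-dihydroxyphenyl)-3,5-dihydroxy-6,7,8-trimethoxy-4H-chromen-4-one (no stereocentre) | COc1c(OC)c(O)c2c(=O)c(O)c(-c3cc(O)ccc3O)oc2c1OC | target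

## Step count and least certain steps

Total step count: 10. Longest linear sequence: 8 steps (steps 1, 2, 3, 6, 7, 8, 9, 10); the ring B branch (steps 4 and 5) joins at step 6.

Step 8 (key step). The most likely failures are electrophilic iodination of the electron-rich ring B, simple addition of ICl across the triple bond without ring closure, and participation of the 2'-benzyloxy oxygen with loss of its benzyl group. All three stem from the same cause: the iodonium source meets several nucleophilic sites before ring C exists. The fallback closes ring C by conjugate addition of a free phenol and places the iodine by directed lithiation. It sets out from 4 and 11 and comes back to the route at 16. Ortho C-acetylation of 4 at its only free ring position with AcOH and BF3·OEt2 would give 1-(2-hydroxy-3,4,5,6-tetramethoxyphenyl)ethan-1-one F1. Claisen–Schmidt condensation of F1 with 11 (KOH, EtOH) would give the chalcone (E)-3-[2,5-bis(benzyloxy)phenyl]-1-(2-hydroxy-3,4,5,6-tetramethoxyphenyl)prop-2-en-1-one F2. Oxidative cyclisation of F2 with catalytic I2 in DMSO at 120 °C would give 2-[2,5-bis(benzyloxy)phenyl]-5,6,7,8-tetramethoxy-4H-chromen-4-one F3. Deprotonation of F3 at C3 with LiN(iPr)2 in THF at −78 °C would give {2-[2,5-bis(benzyloxy)phenyl]-5,6,7,8-tetramethoxy-4-oxo-4H-chromen-3-yl}lithium F4, and quenching with I2 would give 16.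

Step 9. The most likely failures are hydroxide addition at C2 with opening or contraction of the pyranone ring before the copper cycle turns over, protodeiodination at the hindered C3 position, and oxidative cleavage of the copper flavonolate by traces of oxygen. The fallback replaces the C–O coupling by C–B bond formation followed by oxidation, so no hot hydroxide is used. It sets out from 16 and comes back at 17. Miyaura borylation of 16 (B2pin2, Pd(dppf)Cl2, KOAc, dioxane, 80 °C) would give 2-[2,5-bis(benzyloxy)phenyl]-5,6,7,8-tetramethoxy-3-(4,4,5,5-tetramethyl-1,3,2-dioxaborolan-2-yl)-4H-chromen-4-one F5, and oxidation of the C–B bond with NaBO3·4H2O in THF/H2O at rt would give 17.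

Step 10. The most likely failures are demethylation spreading from C5 to C6 once the boron chelate has formed, C-benzylation of ring B if cation trapping is slow, and air oxidation of the liberated hydroquinone during work-up. The fallback separates the two tasks. It sets out from 17 and comes back at 18. Hydrogenolysis of 17 (H2, Pd/C, EtOAc/MeOH, rt) would give 2-(2,5-dihydroxyphenyl)-3-hydroxy-5,6,7,8-tetramethoxy-4H-chromen-4-one F6. Chelation-controlled demethylation of F6 with AlCl3 in MeCN, a milder Lewis acid that stops at the peri ether, followed by dilute HCl work-up under argon, would give 18.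

Step 1. The most likely failures are incomplete or double lithiation of 1 and over-oxidation of the very electron-rich phenol by peroxide to a quinone. The fallback introduces the oxygen through a formyl group. It sets out from 1 and comes back at 4. Rieche formylation (Cl2CHOMe, TiCl4, CH2Cl2, 0 °C) would give 2,3,4,5-tetramethoxybenzaldehyde F7. Baeyer–Villiger oxidation with mCPBA in CH2Cl2 would give 2,3,4,5-tetramethoxyphenyl formate F8, and methanolysis of F8 (K2CO3, MeOH) would give 4.

## Further compounds

F1 | step 8 | 1-(2-hydroxy-3,4,5,6-tetramethoxyphenyl)ethan-1-one | CC(=O)c1c(O)c(OC)c(OC)c(OC)c1OC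
F2 | step 8 | (E)-3-[2,5-bis(benzyloxy)phenyl]-1-(2-hydroxy-3,4,5,6-tetramethoxyphenyl)prop-2-en-1-one | COc1c(OC)c(OC)c(C(=O)/C=C/c2cc(OCc3ccccc3)ccc2OCc2ccccc2)c(O)c1OC
F3 | step 8 | 2-[2,5-bis(benzyloxy)phenyl]-5,6,7,8-tetramethoxy-4H-chromen-4-one | COc1c(OC)c(OC)c2c(=O)cc(-c3cc(OCc4ccccc4)ccc3OCc3ccccc3)oc2c1OC
F4 | step 8 | {2-[2,5-bis(benzyloxy)phenyl]-5,6,7,8-tetramethoxy-4-oxo-4H-chromen-3-yl}lithium | COc1c(OC)c(OC)c2c(=O)c([Li])c(-c3cc(OCc4ccccc4)ccc3OCc3ccccc3)oc2c1OC
F5 | step 9 | 2-[2,5-bis(benzyloxy)phenyl]-5,6,7,8-tetramethoxy-3-(4,4,5,5-tetramethyl-1,3,2-dioxaborolan-2-yl)-4H-chromen-4-one | COc1c(OC)c(OC)c2c(=O)c(B3OC(C)(C)C(C)(C)O3)c(-c3cc(OCc4ccccc4)ccc3OCc3ccccc3)oc2c1OC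
F6 | step 10 | 2-(2,5-dihydroxyphenyl)-3-hydroxy-5,6,7,8-tetramethoxy-4H-chromen-4-one | COc1c(OC)c(OC)c2c(=O)c(O)c(-c3cc(O)ccc3O)oc2c1OC
F7 | step 1 | 2,3,4,5-tetramethoxybenzaldehyde | O=Cc1cc(OC)c(OC)c(OC)c1OC
F8 | step 1 | 2,3,4,5-tetramethoxyphenyl formate | O=COc1cc(OC)c(OC)c(OC)c1OC
A1 | alternative 1 | 1-(2,5-dihydroxy-3,4-dimethoxyphenyl)-2-(methoxymethoxy)-3-[2,5-bis(methoxymethoxy)phenyl]propane-1,3-dione (racemic) | COCOC(C(=O)c1cc(O)c(OC)c(OC)c1O)C(=O)c1cc(OCOC)ccc1OCOC
A2 | alternative 1 | 5,8-dihydroxy-6,7-dimethoxy-3-(methoxymethoxy)-2-[2,5-bis(methoxymethoxy)phenyl]-4H-chromen-4-one | COCOc1c(-c2cc(OCOC)ccc2OCOC)oc2c(O)c(OC)c(OC)c(O)c2c1=O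
A3 | alternative 2 | 2-(benzyloxy)-6-{1-[2,5-bis(benzyloxy)phenyl]-2-oxoethoxy}-3,4,5-trimethoxybenzaldehyde (racemic) | O=CC(Oc1c(C=O)c(OCc2ccccc2)c(OC)c(OC)c1OC)c1cc(OCc2ccccc2)ccc1OCc1ccccc1
A4 | alternative 2 | trans-5-(benzyloxy)-2-[2,5-bis(benzyloxy)phenyl]-3-hydroxy-6,7,8-trimethoxychroman-4-one (racemic, 2R,3R enantiomer drawn) | C(c1ccccc1)Oc1ccc(OCc2ccccc2)c(c1)[C@@H]2[C@H](C(=O)c3c(OCc4ccccc4)c(OC)c(OC)c(OC)c3O2)O
A5 | alternative 3 | 3-(benzyloxy)-2-[2,5-bis(benzyloxy)phenyl]-4H-pyran-4-one | O=c1ccoc(-c2cc(OCc3ccccc3)ccc2OCc2ccccc2)c1OCc1ccccc1
A6 | alternative 3 | dimethyl squarate (3,4-dimethoxycyclobut-3-ene-1,2-dione) | COC1=C(OC)C(=O)C1=O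
A7 | alternative 3 | 4-{5-(benzyloxy)-6-[2,5-bis(benzyloxy)phenyl]-4-oxo-4H-pyran-2-yl}-4-hydroxy-2,3-dimethoxycyclobut-2-en-1-one (racemic) | COC1=C(OC)C(O)(c2cc(=O)c(OCc3ccccc3)c(-c3cc(OCc4ccccc4)ccc3OCc3ccccc3)o2)C1=O
A8 | alternative 3 | 3-(benzyloxy)-2-[2,5-bis(benzyloxy)phenyl]-5,8-dihydroxy-6,7-dimethoxy-4H-chromen-4-one | COc1c(OC)c(O)c2c(=O)c(OCc3ccccc3)c(-c3cc(OCc4ccccc4)ccc3OCc3ccccc3)oc2c1O
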